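The pyran ring of the chroman is cut at O1–C2 and C4a–C4. What remains of it, C2–C3–C4 with the isopropyl and isobutyl branches, is the aldol dimer of isovaleraldehyde, (E)-2-isopropyl-5-methylhex-2-enal, while C4a–C8a–O1 of ring A is the ortho-carbon/oxygen bis-nucleophile of a phenol. The key step joins a 4-hydroxybenzaldehyde, carrying the two other ring A oxygens as benzyl ethers, with this enal in an amine-catalysed asymmetric Friedel–Crafts/hemiacetalisation (formal 3+3) that sets C4 and delivers a chroman-2-ol. Its acetal carbon C2 then takes up 2,4-diformylphloroglucinol through the cyclic oxocarbenium ion, which fixes C3 and C2; hydrogenolysis ends the route.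

Key step: step 2

Remarks (assumptions):
- Chroman numbering is O1, C2, C3, C4, C4a, C5–C8, C8a; ring A is the benzo ring and ring B the 2-aryl ring.
- Compounds 1, 3 and 6 are taken as catalogue chemicals; 3 is sold as an E-rich isomer mixture, and its iminium ion equilibrates the double-bond geometry.
- The pseudoenantiomer of the cinchona primary amine that gives the (4S)-lactol with this α-branched enal is used in step 2, under the same conditions whichever it is.

Step 1
Reactants: 1 3,5-bis(benzyloxy)phenol
Product: 2 2,6-bis(benzyloxy)-4-hydroxybenzaldehyde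
Conditions: POCl3 (1.2 equiv), DMF, 0 °C → rt; then H2O, 50 °C
Reagents that add atoms: N,N-dimethylformamide CN(C)C=O (formyl carbon); water O (formyl oxygen)
Why: Vilsmeier–Haack formylation, in which the chloroiminium ion should attack the ring carbon para to the free OH and between the two benzyloxy groups, as is usual for 3,5-dialkoxyphenols; the hydrogen-bonded ortho-formyl isomer is less polar and is removed by chromatography, and no stereocentre is formed.

Step 2
Reactants: 2 2,6-bis(benzyloxy)-4-hydroxybenzaldehyde; 3 (E)-2-isopropyl-5-methylhex-2-enal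
Product: 5 (4S)-5,7-bis(benzyloxy)-2-hydroxy-4-isobutyl-3-isopropylchromane-6-carbaldehyde (lactol; C2 and C3 epimer mixture), via hydroxy aldehyde 4 (not isolated)
Conditions: 9-amino-9-deoxy-epi-quinine or 9-amino-9-deoxy-epi-quinidine (20 mol%; the pseudoenantiomer that delivers the drawn C4 configuration), TFA (40 mol%), PhMe, 40 °C
Reagents that add atoms: none
Why: The primary amine condenses with enal 3 to an iminium ion (an α-branched enal is engaged by a primary but hardly by a secondary amine); the carbon ortho to the free OH of 2 adds to the β-carbon in a Friedel–Crafts-type conjugate addition (C4a–C4), and after rearomatisation, enamine protonation and hydrolysis the aldehyde 4 closes to the lactol by attack of the same OH on the aldehyde carbon (O1–C2). The closest known reaction type is the amine-catalysed Friedel–Crafts alkylation/hemiacetalisation of electron-rich phenols and naphthols with enals to chroman-2-ols, combined with primary-amine iminium activation of α-branched enals. The pyran ring closes in the 6-exo-trig mode (hemiacetalisation). C4 is set by the catalyst, which must expose the Si face of the enal β-carbon to give (4S); C3 (enamine protonation) and C2 (anomeric carbon) are left unsettled here on purpose, because step 3 passes through a C2=C3 enol ether. The step needs 1,4- over 1,2-addition, secured by the α-isopropyl group that screens the iminium carbon next to an unhindered β-CH; C- over O-alkylation, secured by the reversibility of the oxa-Michael adduct; and a single ring-closure regiochemistry, secured because the two ortho carbons of 2 are equivalent and only the OH para to the formyl group is free.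

Step 3
Reactants: 5 (4S)-5,7-bis(benzyloxy)-2-hydroxy-4-isobutyl-3-isopropylchromane-6-carbaldehyde; 6 2,4,6-trihydroxybenzene-1,3-dicarbaldehyde (2,4-diformylphloroglucinol)
Product: 8 (2R,3R,4S)-5,7-bis(benzyloxy)-2-(3,5-diformyl-2,4,6-trihydroxyphenyl)-4-isobutyl-3-isopropylchromane-6-carbaldehyde, via 4H-chromene 7 (not isolated)
Conditions: TsOH·H2O (5 mol%), 4 Å MS, PhMe, 80 °C; then 6 (3 equiv), TfOH (20 mol%), MeCN, −20 °C → rt
Reagents that add atoms: none
Why: Acid-catalysed dehydration of the lactol should give the cyclic enol ether 7 (erasing C2 and C3), whose protonation at C3 on the face anti to the pseudoaxial C4 isobutyl group gives the 3,4-cis oxocarbenium ion that is captured at C2 by the only free ring carbon of 6, anti to both alkyl groups (2,3-trans), in a Friedel–Crafts C-arylation of the kind used for aryl C-glycosides from glycals; the O1–C2 bond stays intact, any O-aryl acetal reverts, and oxocarbenium epimers equilibrate through 7 so that the least hindered pathway drains them.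

Step 4
Reactants: 8 (2R,3R,4S)-5,7-bis(benzyloxy)-2-(3,5-diformyl-2,4,6-trihydroxyphenyl)-4-isobutyl-3-isopropylchromane-6-carbaldehyde
Product: 9 5-[(2R,3R,4S)-6-formyl-5,7-dihydroxy-4-isobutyl-3-isopropylchroman-2-yl]-2,4,6-trihydroxybenzene-1,3-dicarbaldehyde (target)
Conditions: H2 (1 atm), 10% Pd/C, EtOAc, rt
Reagents that add atoms: none
Why: Hydrogenolysis of the two aryl benzyl ethers under neutral conditions frees the 5- and 7-OH only after the pyran ring is closed through O1, so with no acid or base to open the ring via a quinone methide neither the ring-closure regiochemistry nor the three stereocentres should be touched, and the hydrogen-bonded formyl groups are reduced far more slowly than O-benzyl bonds.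

Compound list
1 | 3,5-bis(benzyloxy)phenol | Oc1cc(OCc2ccccc2)cc(OCc3ccccc3)c1 | starting material
2 | 2,6-bis(benzyloxy)-4-hydroxybenzaldehyde | O=Cc1c(OCc2ccccc2)cc(O)cc1OCc3ccccc3 | intermediate
3 | (E)-2-isopropyl-5-methylhex-2-enal | CC(C)C/C=C(/C=O)C(C)C | starting material
4 | (3S)-3-[2,4-bis(benzyloxy)-3-formyl-6-hydroxyphenyl]-2-isopropyl-5-methylhexanal (C2 epimer mixture) | CC(C)C[C@H](c1c(O)cc(OCc2ccccc2)c(C=O)c1OCc3ccccc3)C(C=O)C(C)C | intermediate (not isolated)
5 | (4S)-5,7-bis(benzyloxy)-2-hydroxy-4-isobutyl-3-isopropylchromane-6-carbaldehyde (C2 and C3 epimer mixture) | CC(C)C[C@@H]1c2c(cc(OCc3ccccc3)c(C=O)c2OCc4ccccc4)OC(O)C1C(C)C | intermediate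
6 | 2,4,6-trihydroxybenzene-1,3-dicarbaldehyde | O=Cc1c(O)cc(O)c(C=O)c1O | starting material
7 | (4S)-5,7-bis(benzyloxy)-4-isobutyl-3-isopropyl-4H-chromene-6-carbaldehyde | CC(C)C[C@@H]1c2c(cc(OCc3ccccc3)c(C=O)c2OCc4ccccc4)OC=C1C(C)C | intermediate (not isolated)
8 | (2R,3R,4S)-5,7-bis(benzyloxy)-2-(3,5-diformyl-2,4,6-trihydroxyphenyl)-4-isobutyl-3-isopropylchromane-6-carbaldehyde | CC(C)C[C@@H]1c2c(cc(OCc3ccccc3)c(C=O)c2OCc4ccccc4)O[C@@H](c5c(O)c(C=O)c(O)c(C=O)c5O)[C@@H]1C(C)C | intermediate
9 | 5-[(2R,3R,4S)-6-formyl-5,7-dihydroxy-4-isobutyl-3-isopropylchroman-2-yl]-2,4,6-trihydroxybenzene-1,3-dicarbaldehyde | CC(C)C[C@@H]1c2c(cc(O)c(C=O)c2O)O[C@@H](c2c(O)c(C=O)c(O)c(C=O)c2O)[C@@H]1C(C)C | target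

Total step count: 4
Longest linear sequence: 4 steps (1 → 2 → 5 → 8 → 9)

Steps most likely to fail

1. Step 2. The hindered α-isopropyl enal may form its iminium ion too slowly, the amine may be tied up as an imine of the aryl aldehyde, the enantiofacial control may be poor, or the reaction may drift into 1,2-addition and 2H-chromene formation. Fallback: setting out from 2 and 3, the same annulation is run without asymmetric induction, using an achiral primary ammonium salt (benzhydrylamine·TFA, PhMe, 60 °C), to give the racemic lactol F1. Dehydration (TsOH·H2O, 4 Å MS, PhMe, 80 °C) gives the racemic 4H-chromene F2, which has C4 as its only stereocentre. Preparative chromatography on a chiral stationary phase (supercritical CO2/iPrOH) separates it into the (4S)-chromene 7 and the (4R)-chromene F3, which is discarded. The route is rejoined at compound 7, which enters the second stage of step 3.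

2. Step 3. The electron-poor arene 6 may attack the oxocarbenium ion too slowly, so that C8 of a second chroman molecule alkylates instead, benzyl groups are lost in acid, or the facial selectivity at C3 and C2 erodes. Fallback: setting out from 5, the same dehydration/arylation is run with the far more nucleophilic phloroglucinol (5 equiv; TsOH·H2O, PhMe, 80 °C, then TfOH cat., MeCN, −20 °C) to give (2R,3R,4S)-5,7-bis(benzyloxy)-4-isobutyl-3-isopropyl-2-(2,4,6-trihydroxyphenyl)chromane-6-carbaldehyde F4. Double Vilsmeier–Haack formylation (POCl3, DMF, then H2O) of the two equivalent free positions of ring B then leads back to compound 8; C8 of ring A is flanked by ether oxygens and deactivated by the formyl group.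

3. Step 4. Formyl groups may be over-reduced, or the benzylic C2–O1 bond hydrogenolysed, before both benzyl ethers are gone. Fallback: setting out from 8, the reductive deprotection is replaced by a Lewis-acid dealkylation with a cation scavenger (BCl3, pentamethylbenzene, CH2Cl2, −78 °C, MeOH quench at −78 °C). Chelation to the ortho formyl group drives cleavage of both benzyl ethers at a temperature at which C2–O1 should not ionise, and this leads directly to compound 9; the fallback makes no new compound (F0).

Further compounds
F1 | step 2 | racemic 5,7-bis(benzyloxy)-2-hydroxy-4-isobutyl-3-isopropylchromane-6-carbaldehyde | CC(C)CC1c2c(cc(OCc3ccccc3)c(C=O)c2OCc4ccccc4)OC(O)C1C(C)C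
F2 | step 2 | racemic 5,7-bis(benzyloxy)-4-isobutyl-3-isopropyl-4H-chromene-6-carbaldehyde | CC(C)CC1c2c(cc(OCc3ccccc3)c(C=O)c2OCc4ccccc4)OC=C1C(C)C
F3 | step 2 | (4R)-5,7-bis(benzyloxy)-4-isobutyl-3-isopropyl-4H-chromene-6-carbaldehyde | CC(C)C[C@H]1c2c(cc(OCc3ccccc3)c(C=O)c2OCc4ccccc4)OC=C1C(C)C
F4 | step 3 | (2R,3R,4S)-5,7-bis(benzyloxy)-4-isobutyl-3-isopropyl-2-(2,4,6-trihydroxyphenyl)chromane-6-carbaldehyde | CC(C)C[C@@H]1c2c(cc(OCc3ccccc3)c(C=O)c2OCc4ccccc4)O[C@@H](c5c(O)cc(O)cc5O)[C@@H]1C(C)C
F0 | step 4 | none | none
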